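**Retrosynthetic overview**

1. Ring C is cut at the O1–C2 bond back to the open 2'-hydroxychalcone. Forward, a catalytic enantioselective 6-endo oxa-Michael closure (the chalcone-to-flavanone isomerisation of flavonoid biosynthesis) forms ring C and sets C2 as S in one event.
2. The chalcone is cut at the aryl–C(=O) bond, not at the enone C=C. Forward, a cinnamoyl (C6–C3) unit is C-acylated onto the tetraoxygenated ring A (Friedel–Crafts), and AlCl3 frees the 2'-OH in the same flask.
3. The ring A partner, 1,2,3,5-tetramethoxybenzene, comes from 3,4,5-trimethoxyphenol by O-methylation; the C6–C3 partner is 3,4-dimethoxycinnamic acid.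
4. Ring order: rings A and B are bought as benzene rings; ring C is the only ring made, and it is made last.

Assumption: the SMILES is read as the (2S)-flavanone; 3,4,5-trimethoxyphenol 1 is taken as the cheap source of ring A because its methyl ether 2 is a costlier catalogue item (if 2 is bought, step 1 falls away).

**Route**

Step 1
Reactants: 1 3,4,5-trimethoxyphenol
Product: 2 1,2,3,5-tetramethoxybenzene
Conditions: MeI (1.5 equiv), K2CO3 (2.0 equiv), acetone, reflux, 8 h, N2
Reagents that add atoms: iodomethane, CI
Why: Williamson ether synthesis, in which the phenoxide of 1 is O-methylated by SN2 attack on MeI; no stereocentre is involved.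

Step 2
Reactants: 3 (E)-3,4-dimethoxycinnamic acid (1.05 equiv); 2 1,2,3,5-tetramethoxybenzene
Product: 6 (2E)-3-(3,4-dimethoxyphenyl)-1-(2-hydroxy-3,4,6-trimethoxyphenyl)prop-2-en-1-one, via (E)-3,4-dimethoxycinnamoyl chloride 4 (not isolated), via hexamethoxychalcone 5 (not isolated)
Conditions: 3, (COCl)2 (1.2 equiv), DMF (cat.), CH2Cl2, 0 °C to rt, volatiles removed in vacuo; then 2, AlCl3 (2.5 equiv), CH2Cl2, 0 °C to rt; ice/1 M HCl work-up; crystallisation from EtOH
Reagents that add atoms: none
Why: Friedel–Crafts acylation by the acylium ion from 4 at the single kind of free position of 2 (attack at C=O of the acid chloride is far faster than conjugate attack at C-β), after which AlCl3, chelated between the ketone oxygen and an ortho OMe, cleaves by chloride SN2 the 2'-OMe that the neighbouring 3'-OMe twists out of the ring plane (the selectivity expected from the acetyl analogue), leaving the 6'-OMe and the ring B ethers intact and the E alkene unchanged; no stereocentre is formed.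

Step 3
Reactants: 6 (2E)-3-(3,4-dimethoxyphenyl)-1-(2-hydroxy-3,4,6-trimethoxyphenyl)prop-2-en-1-one
Product: 7 (2S)-2-(3,4-dimethoxyphenyl)-5,7,8-trimethoxy-2,3-dihydro-4H-1-benzopyran-4-one
Conditions: 1-[3,5-bis(trifluoromethyl)phenyl]-3-[(8R,9R)-6'-methoxycinchonan-9-yl]thiourea (C29H28F6N4OS, 10 mol %), toluene (0.05 M), 25 °C, 48–96 h; short silica pad; crystallisation from MeOH
Reagents that add atoms: none
Why: Proposed new method: the quinuclidine nitrogen of the catalyst takes up the 2'-OH proton while its two thiourea N–H bonds bind the carbonyl oxygen, so the ion-paired phenoxide adds 6-endo-trig to the Si face of C-β of the s-trans enone inside the chiral pocket and the quinuclidinium ion then protonates the thiourea-bound enolate, which sets C2 as S (facial sense taken by analogy with additions of this catalyst family to chalcones), the 6'-OMe group twisting the cinnamoyl unit out of the ring A plane so that closure is fast and lies far on the flavanone side; the closest known reaction type is the cinchona-thiourea-catalysed asymmetric intramolecular oxa-Michael addition of 2'-hydroxychalcones activated by an α-ester group, of which this is the unactivated, chalcone-isomerase-like case.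

**Compound list**

1 | 3,4,5-trimethoxyphenol | COc1cc(O)cc(OC)c1OC | starting material
2 | 1,2,3,5-tetramethoxybenzene | COc1cc(OC)c(OC)c(OC)c1 | intermediate
3 | (E)-3,4-dimethoxycinnamic acid | COc1ccc(/C=C/C(=O)O)cc1OC | starting material
4 | (E)-3,4-dimethoxycinnamoyl chloride | COc1ccc(/C=C/C(=O)Cl)cc1OC | intermediate (not isolated)
5 | (2E)-3-(3,4-dimethoxyphenyl)-1-(2,3,4,6-tetramethoxyphenyl)prop-2-en-1-one (2',3',4',6',3,4-hexamethoxychalcone, formed as its AlCl3 complex) | COc1ccc(/C=C/C(=O)c2c(OC)cc(OC)c(OC)c2OC)cc1OC | intermediate (not isolated)
6 | (2E)-3-(3,4-dimethoxyphenyl)-1-(2-hydroxy-3,4,6-trimethoxyphenyl)prop-2-en-1-one (2'-hydroxy-3',4',6',3,4-pentamethoxychalcone) | COc1ccc(/C=C/C(=O)c2c(OC)cc(OC)c(OC)c2O)cc1OC | intermediate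
7 | (2S)-2-(3,4-dimethoxyphenyl)-5,7,8-trimethoxy-2,3-dihydro-4H-1-benzopyran-4-one | COc1ccc([C@@H]2CC(=O)c3c(OC)cc(OC)c(OC)c3O2)cc1OC | target

**Step count and risks**

Total step count: 3. Longest linear sequence: 3 steps (1 → 2 → 6 → 7); acid 3 enters at step 2 with no steps of its own.

Steps most likely to fail, highest risk first:

Step 3. The enone is not activated and the phenol is held in a hydrogen bond to the carbonyl, so turnover may be slow. The ee may be modest, and it can erode by retro-oxa-Michael opening if the reaction is left long after full conversion. The facial sense rests on a model and was not recalled from a directly matching case. The first run is therefore checked by chiral HPLC and CD (a 2S flavanone gives a positive band near 330 nm and a negative one near 290 nm); the (8S,9S) quinine-derived mirror-image catalyst is at hand if the sense is opposite. The fallback sets out from 6 and comes back at 7. Chalcone 6 is closed without stereocontrol (NaOAc, EtOH, reflux) to racemic 2-(3,4-dimethoxyphenyl)-5,7,8-trimethoxy-2,3-dihydro-4H-1-benzopyran-4-one F1. F1 is resolved by preparative chiral SFC (amylose tris(3,5-dimethylphenylcarbamate) phase, CO2/MeOH) into 7 and (2R)-2-(3,4-dimethoxyphenyl)-5,7,8-trimethoxy-2,3-dihydro-4H-1-benzopyran-4-one F2. F2 is reopened to 6 with KOH in EtOH followed by acidification, and recycled.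

Step 2. The electron-rich arene 2 may add to C-β of the AlCl3-bound enone, AlCl3 may cleave a further ether, or the 6'-OMe may be cleaved in place of the 2'-OMe. The fallback sets out from 2 and comes back at 6. Arene 2 is acetylated with acetyl chloride and AlCl3 in Et2O to 1-(2,3,4,6-tetramethoxyphenyl)ethanone F3, which loses its 2-OMe group in the same flask to give 1-(2-hydroxy-3,4,6-trimethoxyphenyl)ethanone F4. Claisen–Schmidt condensation of F4 with 3,4-dimethoxybenzaldehyde (KOH, EtOH/H2O, rt), then acidification, gives 6. This replaces the acylation by an aldol construction of the enone, at the cost of one more step.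

Step 1. The risk is low; the electron-rich phenoxide can be air-oxidised to a quinone or react incompletely. The fallback sets out from 1 and comes back at 2. It is a Mitsunobu etherification with MeOH (PPh3, diisopropyl azodicarboxylate, THF, 0 °C to rt), which alkylates through an oxyphosphonium electrophile under neutral conditions and never holds a free phenoxide in base. It makes no compound outside the compound list (F0).

**Further compounds**

F1 | step 3 | racemic 2-(3,4-dimethoxyphenyl)-5,7,8-trimethoxy-2,3-dihydro-4H-1-benzopyran-4-one | COc1ccc(C2CC(=O)c3c(OC)cc(OC)c(OC)c3O2)cc1OC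
F2 | step 3 | (2R)-2-(3,4-dimethoxyphenyl)-5,7,8-trimethoxy-2,3-dihydro-4H-1-benzopyran-4-one | COc1ccc([C@H]2CC(=O)c3c(OC)cc(OC)c(OC)c3O2)cc1OC
F3 | step 2 | 1-(2,3,4,6-tetramethoxyphenyl)ethanone | CC(=O)c1c(OC)cc(OC)c(OC)c1OC
F4 | step 2 | 1-(2-hydroxy-3,4,6-trimethoxyphenyl)ethanone | CC(=O)c1c(OC)cc(OC)c(OC)c1O
F0 | step 1 | none | none
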